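**Plan**
1. Retrosynthesis: the ring A–CH2–ring B bridge is cut first (ring A Mannich base plus a B–C–D trimer), then the three aryl–butyryl bonds and the O-alkyl and O-silyl groups, and last three ring bonds of ring C.
2. Enabling feature: ring C (third ring of the SMILES) carries O and C substituents on alternating atoms. Its three oxygens map onto a ketene carbonyl, a 3-ethoxy group and a siloxyalkyne oxygen; its two CH2–aryl carbons ride on the two partners; its sixth carbon, later butyrylated, is the cyclobutenone CH.
3. Forward: the ring B arm becomes cyclobutenone 8 (steps 1–2), the ring D arm becomes siloxyalkyne 15 (steps 3–5), and their benzannulation closes ring C between the two arms (step 6).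
4. Desilylation, one butyryl group per ring and cleavage of all alkyl ethers follow (steps 7–9). Ring A (butyrylfilicinic acid, steps 10–11) is joined last through its Mannich base to the only free carbon of ring B (step 12).
5. Stereochemistry: the target has no stereocentre; the racemic centres of 8 and of the cascade intermediates disappear on aromatisation.

Key step: step 6

Remark: ring A is a tautomeric triketone and is drawn as the dienol form of the target SMILES; 1-(2,4,6-trihydroxyphenyl)butan-1-one is taken as a catalogue compound.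

**Step 1**
Reactants: 1 2,4,6-trimethoxybenzaldehyde
Product: 4 3-(2,4,6-trimethoxyphenyl)propanoic acid, via arylidene Meldrum's acid 2 (not isolated), via benzyl Meldrum's acid 3 (not isolated)
Conditions: 2,2-dimethyl-1,3-dioxane-4,6-dione, HCO2H/Et3N (5:2), 95 °C; then aq. HCl
Reagents that add atoms: Meldrum's acid (2,2-dimethyl-1,3-dioxane-4,6-dione), CC1(C)OC(=O)CC(=O)O1
Why: Tandem Knoevenagel condensation, formate conjugate reduction of the arylidene and hydrolysis with decarboxylation of the malonate acetonide is a known one-pot route from non-enolisable aromatic aldehydes to 3-arylpropanoic acids.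

**Step 2**
Reactants: 4 3-(2,4,6-trimethoxyphenyl)propanoic acid; 5 ethoxyacetylene
Product: 8 3-ethoxy-4-(2,4,6-trimethoxybenzyl)cyclobut-2-en-1-one (racemic), via acid chloride 6 (not isolated), via ketene 7 (not isolated)
Conditions: Me2C=C(Cl)NMe2, CH2Cl2, 0 °C to rt; then 5 (3 equiv), Et3N (slow addition), CH2Cl2, rt
Reagents that add atoms: none
Why: The acid chloride, made under neutral conditions that spare the electron-rich ring, is dehydrochlorinated to the alkylketene, which undergoes the known ketene–alkyne [2+2] cycloaddition with ethoxyacetylene (alkyne CH to the ketene carbonyl carbon) to give the 3-ethoxycyclobutenone, whose new ring stereocentre is racemic and is erased in step 6.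

**Step 3**
Reactants: 9 2,4,6-trimethoxytoluene
Product: 10 ethyl 2-oxo-2-(2,4,6-trimethoxy-3-methylphenyl)acetate
Conditions: ClCOCO2Et, AlCl3, CH2Cl2, −10 °C to 0 °C; aq. HCl
Reagents that add atoms: ethyl chlorooxoacetate, CCOC(=O)C(=O)Cl
Why: Friedel–Crafts acylation of the activated arene at either of its two equivalent free positions should give one glyoxylate, which deactivates the ring against a second acylation.

**Step 4**
Reactants: 10 ethyl 2-oxo-2-(2,4,6-trimethoxy-3-methylphenyl)acetate
Product: 12 ethyl 2-(2,4,6-trimethoxy-3-methylphenyl)acetate, via hydroxy ester 11 (not isolated)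
Conditions: Et3SiH, CF3CO2H, CH2Cl2, 0 °C to rt
Reagents that add atoms: none
Why: Ionic hydrogenation reduces aryl ketones to methylene groups by hydride capture of benzylic cations, which the 2,4,6-trimethoxyaryl group stabilises even next to the ester, while the ester itself is inert.

**Step 5**
Reactants: 12 ethyl 2-(2,4,6-trimethoxy-3-methylphenyl)acetate
Product: 15 1-(triisopropylsilyloxy)-3-(2,4,6-trimethoxy-3-methylphenyl)prop-1-yne, via lithium dibromoenolate 13 (not isolated), via lithium ynolate 14 (not isolated)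
Conditions: CH2Br2, lithium 2,2,6,6-tetramethylpiperidide, THF, −78 °C; LiN(SiMe3)2, −78 to −20 °C; n-BuLi, −78 °C to rt; iPr3SiCl, −78 °C to rt
Reagents that add atoms: dibromomethane, BrCBr; chlorotriisopropylsilane, CC(C)[Si](Cl)(C(C)C)C(C)C
Why: In the Kowalski ester homologation, dibromomethyllithium adds to the ester, bromine–lithium exchange on the dibromoenolate triggers a 1,2-shift of the arylmethyl group to the ynolate, and the bulky silyl chloride traps this on oxygen as the stable silyl ynol ether.

**Step 6**
Reactants: 8 3-ethoxy-4-(2,4,6-trimethoxybenzyl)cyclobut-2-en-1-one; 15 1-(triisopropylsilyloxy)-3-(2,4,6-trimethoxy-3-methylphenyl)prop-1-yne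
Product: 20 3-ethoxy-2-(2,4,6-trimethoxybenzyl)-6-(2,4,6-trimethoxy-3-methylbenzyl)-5-(triisopropylsilyloxy)phenol, via vinylketene 16 (not isolated), via vinylcyclobutenone 17 (not isolated), via dienylketene 18 (not isolated), via cyclohexadienone 19 (not isolated)
Conditions: PhMe, 80 °C then 110 °C (sealed tube), slight excess of 15
Reagents that add atoms: none
Why: Heat opens 8 by a four-electron conrotatory electrocyclic cleavage to vinylketene 16, whose ketene C=C adds to the electron-rich alkyne of 15 in a [2+2] cycloaddition to give 17; a second, reversible four-electron opening gives dienylketene 18, which closes to dienone 19 and tautomerises to phenol 20. The closest known reaction is the Danheiser benzannulation of cyclobutenones with siloxyalkynes to resorcinol monosilyl ethers; thermal opening of 3-ethoxycyclobutenones to vinylketenes is known from ketene–ethoxyacetylene adducts, and 17 is itself a 3-oxygenated cyclobutenone of the kind that opens in every such annulation. Ring C closes by a thermally allowed six-electron disrotatory electrocyclisation of 18, which forms the bond between the former ketene carbon and the carbon bearing the ring B arm, after the [2+2] step has made the two other new ring bonds to the alkyne carbons. No stereocentre is set, since the racemic centres of 8, 17 and 19 are lost on ring opening and aromatisation. The step needs the regiochemistry of the [2+2] addition, which the polarised ynol ether secures because its carbon remote from oxygen is the nucleophile and bonds to the ketene carbonyl carbon, so that the three oxygens end on alternate ring atoms and the free CH lies between OEt and OSi. It also needs the ketenes to meet only the alkyne, which is supported by the neutral conditions, the methoxy-blocked ortho positions of both arms and the outward rotation of the arm in 8 (hydrogen inward at the closing terminus of 18).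

**Step 7**
Reactants: 20 3-ethoxy-2-(2,4,6-trimethoxybenzyl)-6-(2,4,6-trimethoxy-3-methylbenzyl)-5-(triisopropylsilyloxy)phenol
Product: 21 5-ethoxy-4-(2,4,6-trimethoxybenzyl)-2-(2,4,6-trimethoxy-3-methylbenzyl)benzene-1,3-diol
Conditions: Bu4NF, AcOH, THF, 0 °C
Reagents that add atoms: none
Why: Fluoride cleavage of the aryl silyl ether is driven by Si–F bond formation, and the acetic acid buffer keeps the electron-rich resorcinol protonated and leaves the alkyl ethers untouched.

**Step 8**
Reactants: 21 5-ethoxy-4-(2,4,6-trimethoxybenzyl)-2-(2,4,6-trimethoxy-3-methylbenzyl)benzene-1,3-diol; 22 butyryl chloride (first of three equivalents)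
Product: 23 1-[2-ethoxy-4,6-dihydroxy-3-(3-butanoyl-2,4,6-trimethoxybenzyl)-5-(3-butanoyl-2,4,6-trimethoxy-5-methylbenzyl)phenyl]butan-1-one
Conditions: 22 (3.3 equiv), AlCl3 (6 equiv), CH2Cl2/MeNO2, 0 °C; aq. HCl
Reagents that add atoms: butyryl chloride (second equivalent), CCCC(=O)Cl; butyryl chloride (third equivalent), CCCC(=O)Cl
Why: This threefold Friedel–Crafts acylation consumes three molecules of the acid chloride, because each ring offers one most activated free carbon (ring C between OH and OEt, ring D its only CH, ring B one of two equivalent CH) and each acyl group deactivates its ring against a second acylation or ipso attack, so one butyryl group per ring is expected.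

**Step 9**
Reactants: 23 1-[2-ethoxy-4,6-dihydroxy-3-(3-butanoyl-2,4,6-trimethoxybenzyl)-5-(3-butanoyl-2,4,6-trimethoxy-5-methylbenzyl)phenyl]butan-1-one
Product: 24 1-[2,4,6-trihydroxy-3-(3-butanoyl-2,4,6-trihydroxybenzyl)-5-(3-butanoyl-2,4,6-trihydroxy-5-methylbenzyl)phenyl]butan-1-one
Conditions: BBr3 (excess), CH2Cl2, −78 °C to rt; then H2O
Reagents that add atoms: none
Why: Boron tribromide cleaves aryl alkyl ethers by O-complexation and bromide attack on the alkyl group, the five ethers ortho to carbonyl groups reacting fastest through chelates, and methylene-bridged polyalkoxyarenes are known to survive this reagent.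

**Step 10**
Reactants: 25 1-(2,4,6-trihydroxyphenyl)butan-1-one
Product: 27 2-butanoyl-3,5-dihydroxy-4,4-dimethylcyclohexa-2,5-dien-1-one (butyrylfilicinic acid), via monomethyl ketone 26 (not isolated)
Conditions: MeI (2.2 equiv), NaOMe, MeOH, 0 °C to rt; aq. HCl
Reagents that add atoms: iodomethane, CI
Why: Twofold C-methylation of the acylphloroglucinol polyanion at one ring carbon is the classical entry to acylfilicinic acids, and limiting iodomethane should stop the sequence at the dearomatised gem-dimethyl vinylogous acid, whose anion is a weaker nucleophile.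

**Step 11**
Reactants: 27 2-butanoyl-3,5-dihydroxy-4,4-dimethylcyclohexa-2,5-dien-1-one
Product: 28 2-butanoyl-6-[(dimethylamino)methyl]-3,5-dihydroxy-4,4-dimethylcyclohexa-2,5-dien-1-one
Conditions: CH2(NMe2)2, 1,4-dioxane, rt
Reagents that add atoms: bis(dimethylamino)methane, CN(C)CN(C)C
Why: In this Mannich aminomethylation the acidic trione protonates the aminal to the iminium ion, which is captured at the only free, doubly enolic ring carbon of 27.

**Step 12**
Reactants: 24 1-[2,4,6-trihydroxy-3-(3-butanoyl-2,4,6-trihydroxybenzyl)-5-(3-butanoyl-2,4,6-trihydroxy-5-methylbenzyl)phenyl]butan-1-one; 28 2-butanoyl-6-[(dimethylamino)methyl]-3,5-dihydroxy-4,4-dimethylcyclohexa-2,5-dien-1-one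
Product: 30 target CNP0246352.0, via methylene trione 29 (not isolated)
Conditions: 1,4-dioxane, 80 °C, N2
Reagents that add atoms: none
Why: Thermal loss of dimethylamine from the Mannich base gives the exocyclic enone (an ortho-quinone-methide-type acceptor), which should undergo Michael addition by the single unsubstituted carbon of ring B, the established way to unsymmetrical methylene-bridged acylphloroglucinols.

**Compound list**
1 | 2,4,6-trimethoxybenzaldehyde | COc1cc(OC)c(C=O)c(OC)c1 | starting material
2 | 5-(2,4,6-trimethoxybenzylidene)-2,2-dimethyl-1,3-dioxane-4,6-dione | COc1cc(OC)c(C=C2C(=O)OC(C)(C)OC2=O)c(OC)c1 | intermediate (not isolated)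
3 | 5-(2,4,6-trimethoxybenzyl)-2,2-dimethyl-1,3-dioxane-4,6-dione | COc1cc(OC)c(CC2C(=O)OC(C)(C)OC2=O)c(OC)c1 | intermediate (not isolated)
4 | 3-(2,4,6-trimethoxyphenyl)propanoic acid | COc1cc(OC)c(CCC(=O)O)c(OC)c1 | intermediate
5 | ethoxyacetylene | CCOC#C | starting material
6 | 3-(2,4,6-trimethoxyphenyl)propanoyl chloride | COc1cc(OC)c(CCC(=O)Cl)c(OC)c1 | intermediate (not isolated)
7 | 3-(2,4,6-trimethoxyphenyl)prop-1-en-1-one (the monoalkylketene) | COc1cc(OC)c(CC=C=O)c(OC)c1 | intermediate (not isolated)
8 | 3-ethoxy-4-(2,4,6-trimethoxybenzyl)cyclobut-2-en-1-one, racemic | O=C1C=C(OCC)C1Cc1c(OC)cc(OC)cc1OC | intermediate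
9 | 2,4,6-trimethoxytoluene | Cc1c(OC)cc(OC)cc1OC | starting material
10 | ethyl 2-oxo-2-(2,4,6-trimethoxy-3-methylphenyl)acetate | CCOC(=O)C(=O)c1c(OC)c(C)c(OC)cc1OC | intermediate
11 | ethyl 2-hydroxy-2-(2,4,6-trimethoxy-3-methylphenyl)acetate, racemic | CCOC(=O)C(O)c1c(OC)c(C)c(OC)cc1OC | intermediate (not isolated)
12 | ethyl 2-(2,4,6-trimethoxy-3-methylphenyl)acetate | CCOC(=O)Cc1c(OC)c(C)c(OC)cc1OC | intermediate
13 | lithium 1,1-dibromo-3-(2,4,6-trimethoxy-3-methylphenyl)prop-1-en-2-olate | [Li+].[O-]C(Cc1c(OC)c(C)c(OC)cc1OC)=C(Br)Br | intermediate (not isolated)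
14 | lithium 3-(2,4,6-trimethoxy-3-methylphenyl)prop-1-yn-1-olate | [Li+].[O-]C#CCc1c(OC)c(C)c(OC)cc1OC | intermediate (not isolated)
15 | 1-(triisopropylsilyloxy)-3-(2,4,6-trimethoxy-3-methylphenyl)prop-1-yne | CC(C)[Si](OC#CCc1c(OC)c(C)c(OC)cc1OC)(C(C)C)C(C)C | intermediate
16 | (3Z)-3-ethoxy-5-(2,4,6-trimethoxyphenyl)penta-1,3-dien-1-one (arm trans to the ketene carbon) | O=C=C/C(OCC)=C/Cc1c(OC)cc(OC)cc1OC | intermediate (not isolated)
17 | 4-[(1Z)-1-ethoxy-3-(2,4,6-trimethoxyphenyl)prop-1-enyl]-2-(2,4,6-trimethoxy-3-methylbenzyl)-3-(triisopropylsilyloxy)cyclobut-2-en-1-one, racemic | O=C1C(Cc2c(OC)c(C)c(OC)cc2OC)=C(O[Si](C(C)C)(C(C)C)C(C)C)C1/C(OCC)=C/Cc1c(OC)cc(OC)cc1OC | intermediate (not isolated)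
18 | (3E,5Z)-5-ethoxy-2-(2,4,6-trimethoxy-3-methylbenzyl)-7-(2,4,6-trimethoxyphenyl)-3-(triisopropylsilyloxy)hepta-1,3,5-trien-1-one | O=C=C(Cc1c(OC)c(C)c(OC)cc1OC)/C(O[Si](C(C)C)(C(C)C)C(C)C)=C\C(OCC)=C\Cc1c(OC)cc(OC)cc1OC | intermediate (not isolated)
19 | 5-ethoxy-6-(2,4,6-trimethoxybenzyl)-2-(2,4,6-trimethoxy-3-methylbenzyl)-3-(triisopropylsilyloxy)cyclohexa-2,4-dien-1-one, racemic | O=C1C(Cc2c(OC)c(C)c(OC)cc2OC)=C(O[Si](C(C)C)(C(C)C)C(C)C)C=C(OCC)C1Cc1c(OC)cc(OC)cc1OC | intermediate (not isolated)
20 | 3-ethoxy-2-(2,4,6-trimethoxybenzyl)-6-(2,4,6-trimethoxy-3-methylbenzyl)-5-(triisopropylsilyloxy)phenol | Oc1c(Cc2c(OC)cc(OC)cc2OC)c(OCC)cc(O[Si](C(C)C)(C(C)C)C(C)C)c1Cc1c(OC)c(C)c(OC)cc1OC | intermediate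
21 | 5-ethoxy-4-(2,4,6-trimethoxybenzyl)-2-(2,4,6-trimethoxy-3-methylbenzyl)benzene-1,3-diol | Oc1c(Cc2c(OC)cc(OC)cc2OC)c(OCC)cc(O)c1Cc1c(OC)c(C)c(OC)cc1OC | intermediate
22 | butyryl chloride | CCCC(=O)Cl | starting material
23 | 1-[2-ethoxy-4,6-dihydroxy-3-(3-butanoyl-2,4,6-trimethoxybenzyl)-5-(3-butanoyl-2,4,6-trimethoxy-5-methylbenzyl)phenyl]butan-1-one | CCCC(=O)c1c(OC)cc(OC)c(Cc2c(O)c(Cc3c(OC)c(C)c(OC)c(C(=O)CCC)c3OC)c(O)c(C(=O)CCC)c2OCC)c1OC | intermediate
24 | 1-[2,4,6-trihydroxy-3-(3-butanoyl-2,4,6-trihydroxybenzyl)-5-(3-butanoyl-2,4,6-trihydroxy-5-methylbenzyl)phenyl]butan-1-one | CCCC(=O)c1c(O)cc(O)c(Cc2c(O)c(Cc3c(O)c(C)c(O)c(C(=O)CCC)c3O)c(O)c(C(=O)CCC)c2O)c1O | intermediate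
25 | 1-(2,4,6-trihydroxyphenyl)butan-1-one | CCCC(=O)c1c(O)cc(O)cc1O | starting material
26 | 1-(2,4,6-trihydroxy-3-methylphenyl)butan-1-one | CCCC(=O)c1c(O)cc(O)c(C)c1O | intermediate (not isolated)
27 | 2-butanoyl-3,5-dihydroxy-4,4-dimethylcyclohexa-2,5-dien-1-one (butyrylfilicinic acid) | CCCC(=O)C1=C(O)C(C)(C)C(O)=CC1=O | intermediate
28 | 2-butanoyl-6-[(dimethylamino)methyl]-3,5-dihydroxy-4,4-dimethylcyclohexa-2,5-dien-1-one | CCCC(=O)C1=C(O)C(C)(C)C(O)=C(CN(C)C)C1=O | intermediate
29 | 2-butanoyl-3-hydroxy-4,4-dimethyl-6-methylidenecyclohex-2-ene-1,5-dione | CCCC(=O)C1=C(O)C(C)(C)C(=O)C(=C)C1=O | intermediate (not isolated)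
30 | 2-butanoyl-6-[[3-butanoyl-5-[[3-butanoyl-5-[(3-butanoyl-2,4,6-trihydroxy-5-methylphenyl)methyl]-2,4,6-trihydroxyphenyl]methyl]-2,4,6-trihydroxyphenyl]methyl]-3,5-dihydroxy-4,4-dimethylcyclohexa-2,5-dien-1-one (CNP0246352.0, no stereocentre) | CCCC(=O)C1=C(O)C(C)(C)C(O)=C(Cc2c(O)c(Cc3c(O)c(Cc4c(O)c(C)c(O)c(C(=O)CCC)c4O)c(O)c(C(=O)CCC)c3O)c(O)c(C(=O)CCC)c2O)C1=O | target

**Step count**
Total: 12 steps. Longest linear sequence: 8 steps (steps 3, 4, 5, 6, 7, 8, 9 and 12, from 9).

**Steps most likely to fail**

Step 6. The vinylogous-ester cyclobutenone may open too slowly, so that the siloxyalkyne is lost by thermal rearrangement, or the vinylketene is lost by self-addition, before the [2+2] step. The fallback sets out from 8 and 15 and drives the first ring opening with light instead of heat. Irradiation of cyclobutenones (300 nm, CH2Cl2, rt) is a known way to generate vinylketenes at room temperature. The cascade would then be run in two operations: the photochemical stage should stop at vinylcyclobutenone 17, which is isolated and heated separately (PhMe, 110 °C) to come back to the route at 20. New compounds: none F0.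

Step 8. The acid may attack the diarylmethane bridges (ipso protonation and loss of a trialkoxybenzyl cation) before the rings are deactivated, and the flanked ring C carbon may react incompletely or on oxygen. The fallback sets out from 21 and replaces electrophilic substitution by directed ortho-metalation. Methylation of both phenols (MeI, K2CO3, DMF) should give 5-ethoxy-1,3-dimethoxy-4-(2,4,6-trimethoxybenzyl)-2-(2,4,6-trimethoxy-3-methylbenzyl)benzene F1. Each CH to be acylated then lies between two alkoxy groups, so threefold lithiation (n-BuLi, TMEDA, THF, 0 °C) and quench with N-methoxy-N-methylbutanamide should give the per-ether tris-ketone 1-[2-ethoxy-4,6-dimethoxy-3-(3-butanoyl-2,4,6-trimethoxybenzyl)-5-(3-butanoyl-2,4,6-trimethoxy-5-methylbenzyl)phenyl]butan-1-one F2. BBr3 (CH2Cl2, −78 °C to rt) then cleaves all nine ethers and comes back to the route at 24.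

Step 12. Methylene bridges may exchange by reversible retro-Michael and retro-Mannich steps, and the ring A Mannich base may couple with itself to the symmetrical dimer. The fallback sets out from 24 and reverses the roles of the partners. Aminomethylation of the free ring B carbon (CH2(NMe2)2, dioxane, rt) should give the Mannich base of trimer 24 that carries a (dimethylamino)methyl group on the free carbon of ring B F3. Heating F3 with an excess of the cheap carbon acid 27 (dioxane, 80 °C) lets ring B act as the acceptor and comes back to the route at 30.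

**Further compounds**
F0 | step 6 | none | none
F1 | step 8 | 5-ethoxy-1,3-dimethoxy-4-(2,4,6-trimethoxybenzyl)-2-(2,4,6-trimethoxy-3-methylbenzyl)benzene | COc1c(Cc2c(OC)cc(OC)cc2OC)c(OCC)cc(OC)c1Cc1c(OC)c(C)c(OC)cc1OC
F2 | step 8 | 1-[2-ethoxy-4,6-dimethoxy-3-(3-butanoyl-2,4,6-trimethoxybenzyl)-5-(3-butanoyl-2,4,6-trimethoxy-5-methylbenzyl)phenyl]butan-1-one | CCCC(=O)c1c(OC)cc(OC)c(Cc2c(OC)c(Cc3c(OC)c(C)c(OC)c(C(=O)CCC)c3OC)c(OC)c(C(=O)CCC)c2OCC)c1OC
F3 | step 12 | trimer 24 carrying a (dimethylamino)methyl group on the free carbon of ring B | CCCC(=O)c1c(O)c(CN(C)C)c(O)c(Cc2c(O)c(Cc3c(O)c(C)c(O)c(C(=O)CCC)c3O)c(O)c(C(=O)CCC)c2O)c1O
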